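The synthesis rests on cutting the C1–C2 bond of the syringyl-bearing oxolane (ring B: C1, C2, O3, C4, C5). The precursor is a monocyclic oxolan-3-one: ring A with C1 as a ketone, carrying the syringyl unit merely as a benzyl ether on the C4 oxygen. A Norrish–Yang photocyclisation turns it into the furofuran. Because O3 occupies the position gamma to the C1 carbonyl, only the delta benzylic C2–H bonds are within reach. 1,6-Hydrogen transfer followed by biradical collapse creates the C1–C2 bond, the tertiary carbinol and the benzylic stereocentre in one operation, the C5 tether enforcing cis fusion. C5 and C6 come from an iridium-catalysed anti-selective (hydroxymethyl)allylation of silylated vanillin.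

Key step: step 9

Remark on numbering: the lignan numbering of the 3,7-dioxabicyclo[3.3.0]octane is used for all intermediates. C1 is the carbinol bridgehead, C2 the syringyl CH, O3, C4 a CH2, C5 the bridgehead CH, C6 the guaiacyl CH, O7, C8 a CH2. Ring A is C1, C5, C6, O7, C8 and ring B is C1, C2, O3, C4, C5. The target is (1S,2R,5R,6S), with both aryl groups exo.

Assumption: (S)-SEGPHOS is taken to direct the allyl group to the Si face of the aldehyde in step 5; if it favours the other face, (R)-SEGPHOS is used and nothing else changes.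

Step 1
Reactants: 1 vanillin
Product: 2 3-methoxy-4-(triisopropylsilyloxy)benzaldehyde
Conditions: TIPSCl, imidazole, DMF, rt
Reagents that add atoms: triisopropylsilyl chloride, CC(C)[Si](Cl)(C(C)C)C(C)C
Why: Imidazole-promoted O-silylation masks the phenol, which would interfere with the iridium catalyst and quench the later photoreaction, as a bulky ether that withstands mild base, peracid, periodinane and light.

Step 2
Reactants: 3 syringaldehyde
Product: 4 3,5-dimethoxy-4-(triisopropylsilyloxy)benzaldehyde
Conditions: TIPSCl, imidazole, DMAP (cat.), DMF, 40 °C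
Reagents that add atoms: triisopropylsilyl chloride, CC(C)[Si](Cl)(C(C)C)C(C)C
Why: The same O-silylation, helped by DMAP and gentle warming because the phenol is flanked by two methoxy groups.

Step 3
Reactants: 4 3,5-dimethoxy-4-(triisopropylsilyloxy)benzaldehyde
Product: 5 [3,5-dimethoxy-4-(triisopropylsilyloxy)phenyl]methanol
Conditions: NaBH4, THF–MeOH, 0 °C
Reagents that add atoms: none
Why: Chemoselective borohydride reduction of the aldehyde, the hindered aryl silyl ether being inert at this temperature.

Step 4
Reactants: 5 [3,5-dimethoxy-4-(triisopropylsilyloxy)phenyl]methanol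
Product: 6 3,5-dimethoxy-4-(triisopropylsilyloxy)benzyl bromide
Conditions: CBr4, PPh3, CH2Cl2, 0 °C
Reagents that add atoms: carbon tetrabromide, BrC(Br)(Br)Br
Why: The Appel bromination displaces the oxyphosphonium ion by SN2 under neutral conditions, so the silyl ether and the electron-rich ring stay untouched.

Step 5
Reactants: 2 3-methoxy-4-(triisopropylsilyloxy)benzaldehyde; 7 4-vinyl-1,3-dioxolan-2-one (racemic)
Product: 8 (1S,2R)-1-[3-methoxy-4-(triisopropylsilyloxy)phenyl]-2-vinylpropane-1,3-diol (anti)
Conditions: [Ir(cod)Cl]2 (cat.), (S)-SEGPHOS (cat.), 4-cyano-3-nitrobenzoic acid (cat.), K3PO4 (cat.), i-PrOH (2 equiv), THF, 90 °C, sealed tube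
Reagents that add atoms: none
Why: In this transfer-hydrogenative carbonyl (hydroxymethyl)allylation the catalyst formed from [Ir(cod)Cl]2, SEGPHOS and the nitrobenzoic acid ionises the allylic carbonate 7 with loss of CO2, isopropanol acts as terminal reductant, and the (E)-σ-(hydroxymethyl)allyl complex of trivalent iridium adds to the Si face of 2 through a closed chair transition state, so that the ligand sets C6 (S) and the chair geometry sets C5 (R) anti to it.

Step 6
Reactants: 8 (1S,2R)-1-[3-methoxy-4-(triisopropylsilyloxy)phenyl]-2-vinylpropane-1,3-diol; 6 3,5-dimethoxy-4-(triisopropylsilyloxy)benzyl bromide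
Product: 9 (1S,2R)-2-({[3,5-dimethoxy-4-(triisopropylsilyloxy)benzyl]oxy}methyl)-1-[3-methoxy-4-(triisopropylsilyloxy)phenyl]but-3-en-1-ol
Conditions: Ag2O, CH2Cl2, rt, dark
Reagents that add atoms: none
Why: In this Ag2O-mediated Williamson-type monoalkylation of a diol the unhindered primary hydroxyl should react faster than the hindered secondary benzylic one, under conditions free of strong base that spare both silyl ethers.

Step 7
Reactants: 9 (1S,2R)-2-({[3,5-dimethoxy-4-(triisopropylsilyloxy)benzyl]oxy}methyl)-1-[3-methoxy-4-(triisopropylsilyloxy)phenyl]but-3-en-1-ol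
Product: 11 (4S,5S)-4-({[3,5-dimethoxy-4-(triisopropylsilyloxy)benzyl]oxy}methyl)-5-[3-methoxy-4-(triisopropylsilyloxy)phenyl]oxolan-3-ol (both C3 epimers), via epoxy alcohol 10 (not isolated)
Conditions: mCPBA, CH2Cl2, 0 °C to rt; then camphorsulfonic acid (cat.), rt
Reagents that add atoms: 3-chloroperoxybenzoic acid, O=C(OO)c1cccc(Cl)c1
Why: Prilezhaev epoxidation of the vinyl group is followed by acid-catalysed opening of the terminal epoxide by the benzylic hydroxyl at the unsubstituted carbon C8 (5-endo-tet, preferred over the strained 4-exo oxetane), which closes ring A with C6 and C5 untouched, while the new carbinol centre is irrelevant because it is oxidised next.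

Step 8
Reactants: 11 (4S,5S)-4-({[3,5-dimethoxy-4-(triisopropylsilyloxy)benzyl]oxy}methyl)-5-[3-methoxy-4-(triisopropylsilyloxy)phenyl]oxolan-3-ol
Product: 12 (4R,5S)-4-({[3,5-dimethoxy-4-(triisopropylsilyloxy)benzyl]oxy}methyl)-5-[3-methoxy-4-(triisopropylsilyloxy)phenyl]oxolan-3-one (4,5-trans)
Conditions: Dess–Martin periodinane, CH2Cl2, 0 °C to rt
Reagents that add atoms: none
Why: The Dess–Martin oxidation converts both carbinol epimers into one ketone without base, so neither beta-alkoxy group is eliminated, and the 4,5-trans arrangement is also the thermodynamic one, so C5 is not at risk.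

Step 9
Reactants: 12 (4R,5S)-4-({[3,5-dimethoxy-4-(triisopropylsilyloxy)benzyl]oxy}methyl)-5-[3-methoxy-4-(triisopropylsilyloxy)phenyl]oxolan-3-one
Product: 14 (1S,2R,5R,6S)-O,O'-bis(triisopropylsilyl)fraxiresinol, via 1,5-biradical 13 (not isolated)
Conditions: hν (medium-pressure Hg lamp, Pyrex filter, λ > 290 nm), degassed benzene, high dilution, rt
Reagents that add atoms: none
Why: Excitation of the n,π* band of the ring A ketone (C1=O) is followed by 1,6-hydrogen atom transfer from the syringyl OCH2 group (C2–H) through a seven-membered transition state, and the resulting 1,5-biradical 13 (C1 ketyl, C2 benzylic alpha-oxy radical) collapses by radical recombination to the C1–C2 bond. This is the Norrish–Yang cyclisation in its delta-hydrogen variant, the known route from beta-alkoxy ketones to oxolan-3-ols. Ring B is closed as a five-membered ring by 1,5-biradical coupling, so no ionic trajectory rule is at stake and C2 needs neither a leaving group nor an activating group. C1 is controlled by C5, because the three-atom C4–O3–C2 tether can reach the ketyl carbon only from the face that carries C4, which enforces the cis-fused bicycle with the hydroxyl on the convex face. C2 is controlled by the bicyclic transition state, in which the freely rotating planar benzylic radical should place the bulky aryl group on the convex (exo) face, away from C8 of ring A, and leave its hydrogen endo. The step needs site-selective hydrogen abstraction, and this is secured by O3 occupying the gamma position (no gamma hydrogen, hence no cyclobutanol and no cleavage), by the weak doubly activated C2–H bonds, by the ring-locked C6–H lying out of reach of the carbonyl oxygen, and by silylation of both phenols, which would otherwise quench the excited ketone.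

Step 10
Reactants: 14 (1S,2R,5R,6S)-O,O'-bis(triisopropylsilyl)fraxiresinol
Product: 15 fraxiresinol
Conditions: TBAF, AcOH, THF, 0 °C
Reagents that add atoms: none
Why: Fluoride cleaves both aryl Si–O bonds, while the acetic acid buffer keeps the phenols protonated so that the benzylic ether centres C2 and C6 of the furofuran are not epimerised.

Compound list
1 | vanillin | COc1cc(C=O)ccc1O | starting material
2 | 3-methoxy-4-(triisopropylsilyloxy)benzaldehyde | COc1cc(C=O)ccc1O[Si](C(C)C)(C(C)C)C(C)C | intermediate
3 | syringaldehyde | COc1cc(C=O)cc(OC)c1O | starting material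
4 | 3,5-dimethoxy-4-(triisopropylsilyloxy)benzaldehyde | COc1cc(C=O)cc(OC)c1O[Si](C(C)C)(C(C)C)C(C)C | intermediate
5 | [3,5-dimethoxy-4-(triisopropylsilyloxy)phenyl]methanol | COc1cc(CO)cc(OC)c1O[Si](C(C)C)(C(C)C)C(C)C | intermediate
6 | 3,5-dimethoxy-4-(triisopropylsilyloxy)benzyl bromide | COc1cc(CBr)cc(OC)c1O[Si](C(C)C)(C(C)C)C(C)C | intermediate
7 | 4-vinyl-1,3-dioxolan-2-one (racemic) | C=CC1COC(=O)O1 | starting material
8 | (1S,2R)-1-[3-methoxy-4-(triisopropylsilyloxy)phenyl]-2-vinylpropane-1,3-diol | COc1cc([C@@H](O)[C@H](C=C)CO)ccc1O[Si](C(C)C)(C(C)C)C(C)C | intermediate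
9 | (1S,2R)-2-({[3,5-dimethoxy-4-(triisopropylsilyloxy)benzyl]oxy}methyl)-1-[3-methoxy-4-(triisopropylsilyloxy)phenyl]but-3-en-1-ol | COc1cc([C@@H](O)[C@H](C=C)COCc2cc(OC)c(O[Si](C(C)C)(C(C)C)C(C)C)c(OC)c2)ccc1O[Si](C(C)C)(C(C)C)C(C)C | intermediate
10 | epoxy alcohol, the oxirane of the vinyl group of 9 (both oxirane epimers, C5 and C6 as in 9) | COc1cc([C@@H](O)[C@H](C2CO2)COCc2cc(OC)c(O[Si](C(C)C)(C(C)C)C(C)C)c(OC)c2)ccc1O[Si](C(C)C)(C(C)C)C(C)C | intermediate
11 | (4S,5S)-4-({[3,5-dimethoxy-4-(triisopropylsilyloxy)benzyl]oxy}methyl)-5-[3-methoxy-4-(triisopropylsilyloxy)phenyl]oxolan-3-ol (both C3 epimers) | COc1cc([C@H]2OCC(O)[C@@H]2COCc2cc(OC)c(O[Si](C(C)C)(C(C)C)C(C)C)c(OC)c2)ccc1O[Si](C(C)C)(C(C)C)C(C)C | intermediate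
12 | (4R,5S)-4-({[3,5-dimethoxy-4-(triisopropylsilyloxy)benzyl]oxy}methyl)-5-[3-methoxy-4-(triisopropylsilyloxy)phenyl]oxolan-3-one | COc1cc([C@H]2OCC(=O)[C@@H]2COCc2cc(OC)c(O[Si](C(C)C)(C(C)C)C(C)C)c(OC)c2)ccc1O[Si](C(C)C)(C(C)C)C(C)C | intermediate
13 | 1,5-biradical (C1 ketyl radical, C2 benzylic alpha-oxy radical) | COc1cc([C@H]2OC[C](O)[C@@H]2CO[CH]c2cc(OC)c(O[Si](C(C)C)(C(C)C)C(C)C)c(OC)c2)ccc1O[Si](C(C)C)(C(C)C)C(C)C | intermediate
14 | (1S,2R,5R,6S)-O,O'-bis(triisopropylsilyl)fraxiresinol | COc1cc([C@H]2OC[C@]3(O)[C@@H](c4cc(OC)c(O[Si](C(C)C)(C(C)C)C(C)C)c(OC)c4)OC[C@H]23)ccc1O[Si](C(C)C)(C(C)C)C(C)C | intermediate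
15 | fraxiresinol, (1S,2R,5R,6S)-2-(4-hydroxy-3,5-dimethoxyphenyl)-6-(4-hydroxy-3-methoxyphenyl)-3,7-dioxabicyclo[3.3.0]octan-1-ol | COc1cc([C@H]2OC[C@]3(O)[C@@H](c4cc(OC)c(O)c(OC)c4)OC[C@H]23)ccc1O | target

Total step count: 10
Longest linear sequence: 8 steps (3, 4, 5, 6, 9, 11, 12, 14, 15)

Steps most likely to fail

Risk 1, step 9.
- **What may go wrong:** alpha-cleavage of the excited oxolanone, with decarbonylation or loss of configuration at C5. Unproductive reverse hydrogen transfer may occur. The electron-rich arenes may quench the excited state by charge transfer. Exo/endo selectivity at C2 in the biradical collapse may be poor.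
- **Fallback:** it sets out from ketone 12 and bromide 6 and comes back at 14, closing ring B through C2–O3 instead of C1–C2.
 - Bromide 6 and PPh3 in toluene give the phosphonium bromide F1.
 - KN(SiMe3)2 in THF at −78 °C converts it into the benzylic ylide F2, and a Wittig olefination of 12 gives the benzylidene oxolane F3 as an E/Z mixture.
 - Dihydroxylation with OsO4 (cat.) and N-methylmorpholine N-oxide should deliver oxygen to C1 from the face opposite to the C4 side chain, giving the diol F4 with the C1 hydroxyl already on the convex side.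
 - Catalytic CF3CO2H in wet CH2Cl2 then ionises the benzylic C2 hydroxyl. The O3 ether oxygen traps the cation and sheds its own syringylmethyl group (debenzylative cycloetherification).
 - The exo aryl group should result from thermodynamic control.

Risk 2, step 7.
- **What may go wrong:** sluggish epoxidation of the monosubstituted alkene, competing 4-exo closure, participation of the benzyl ether oxygen in the epoxide opening, or acid ionisation of the electron-rich benzylic alcohol.
- **Fallback:** it sets out from 9 and comes back at 11, replacing the endo epoxide opening by an exo displacement.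
 - OsO4 (cat.) with N-methylmorpholine N-oxide gives the triol F5 as a mixture at C1.
 - TsCl in pyridine at 0 °C sulfonylates the primary C8 hydroxyl to the monotosylate F6.
 - Warming in pyridine lets the neutral C6 hydroxyl displace the tosylate (5-exo-tet, SN2 at C8), with C5 and C6 untouched.

Risk 3, step 5.
- **What may go wrong:** erosion of anti selectivity or enantioselectivity with the electron-rich aldehyde, and loss of the aryl silyl ether to base at 90 °C.
- **Fallback:** it sets out from bromide 6 and aldehyde 2 and comes back at 9, so it also makes the selective etherification of step 6 unnecessary.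
 - Commercial cis-but-2-ene-1,4-diol is monoalkylated with 6 (Ag2O, CH2Cl2) to the allylic alcohol F7.
 - Borylation with B2pin2 under Pd(MeCN)4(BF4)2 catalysis in DMSO–MeOH gives, through the syn π-allyl complex, the linear (E)-allylboronate F8.
 - Allylboration of 2 follows in toluene at −30 °C, catalysed by the chiral phosphoric acid TRIP, with the enantiomer chosen for Si-face attack. It should give, through a chair transition state, the anti-configured pinacol borate F9.
 - Aqueous work-up hydrolyses this to 9.

Further compounds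
F1 | step 9 | [3,5-dimethoxy-4-(triisopropylsilyloxy)benzyl]triphenylphosphonium bromide | COc1cc(C[P+](c2ccccc2)(c2ccccc2)c2ccccc2)cc(OC)c1O[Si](C(C)C)(C(C)C)C(C)C.[Br-]
F2 | step 9 | [3,5-dimethoxy-4-(triisopropylsilyloxy)benzylidene]triphenylphosphorane | COc1cc(C=P(c2ccccc2)(c2ccccc2)c2ccccc2)cc(OC)c1O[Si](C(C)C)(C(C)C)C(C)C
F3 | step 9 | benzylidene oxolane, C1=C2 alkene from 12 (E/Z mixture, C5 and C6 as in 12) | COc1cc([C@H]2OCC(=Cc3cc(OC)c(O[Si](C(C)C)(C(C)C)C(C)C)c(OC)c3)[C@@H]2COCc2cc(OC)c(O[Si](C(C)C)(C(C)C)C(C)C)c(OC)c2)ccc1O[Si](C(C)C)(C(C)C)C(C)C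
F4 | step 9 | C1,C2-diol of F3 (C1 hydroxyl trans to the C4 side chain, C2 unassigned) | COc1cc([C@H]2OC[C@](O)(C(O)c3cc(OC)c(O[Si](C(C)C)(C(C)C)C(C)C)c(OC)c3)[C@@H]2COCc2cc(OC)c(O[Si](C(C)C)(C(C)C)C(C)C)c(OC)c2)ccc1O[Si](C(C)C)(C(C)C)C(C)C
F5 | step 7 | triol from dihydroxylation of 9 (both C1 epimers) | COc1cc([C@@H](O)[C@H](C(O)CO)COCc2cc(OC)c(O[Si](C(C)C)(C(C)C)C(C)C)c(OC)c2)ccc1O[Si](C(C)C)(C(C)C)C(C)C
F6 | step 7 | primary (C8) monotosylate of F5 | COc1cc([C@@H](O)[C@H](C(O)COS(=O)(=O)c2ccc(C)cc2)COCc2cc(OC)c(O[Si](C(C)C)(C(C)C)C(C)C)c(OC)c2)ccc1O[Si](C(C)C)(C(C)C)C(C)C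
F7 | step 5 | (Z)-4-{[3,5-dimethoxy-4-(triisopropylsilyloxy)benzyl]oxy}but-2-en-1-ol | COc1cc(COC/C=C\CO)cc(OC)c1O[Si](C(C)C)(C(C)C)C(C)C
F8 | step 5 | (E)-4-{[3,5-dimethoxy-4-(triisopropylsilyloxy)benzyl]oxy}but-2-enylboronic acid pinacol ester | COc1cc(COC/C=C/CB2OC(C)(C)C(C)(C)O2)cc(OC)c1O[Si](C(C)C)(C(C)C)C(C)C
F9 | step 5 | pinacol borate of 9 (O-boryl at the C6 oxygen) | COc1cc([C@@H](OB2OC(C)(C)C(C)(C)O2)[C@H](C=C)COCc2cc(OC)c(O[Si](C(C)C)(C(C)C)C(C)C)c(OC)c2)ccc1O[Si](C(C)C)(C(C)C)C(C)C
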